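**Retrosynthetic overview**

1. Labels: ring A = C1–C4 plus C5 and C10; aromatic ring B = C5–C10 (C7 bears OH); quinone ring C = C8, C9, C11 (C=O), C12 (OMe), C13 (iPr), C14 (C=O). The strategy rests on the C1 methylene of ring A being peri to the C11 carbonyl and 1,4 across ring A from the C4 carboxyl.
2. Last disconnection: the C1–O lactone bond. The 1-deoxy quinone acid 22 (C7 acetate) is irradiated, the C11 carbonyl takes a C1 hydrogen and the C4 carboxyl closes the bridged lactone; reoxidation and deacetylation follow.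
3. Ring C (bonds C9–C11 and C8–C14): aryllithium from bromide 11 adds to 3-methoxy-4-isopropylcyclobutenedione 14, then thermal ring expansion and oxidation.
4. Ring A and the C4 stereocentre (bond C4–C5): asymmetric Pd-catalysed intramolecular α-arylation of aldehyde 8, which comes from B-alkyl Suzuki coupling of iodide 4 with alkenol 5 (bond C1–C10).
5. Ring order: ring B is bought, then ring A, then ring C, then the lactone ring.

Key step: step 13

Remark: compound names use phenanthrene numbering, in which C1 and C4 are C4 and C1 of the labels above.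
Remark: the sense of induction of the P,N ligand in step 5 is not assumed; the antipode that gives (S)-aldehyde 9 is to be fixed in a small test run, both antipodes being commercial.
Remark: excess 9-BBN may O-borylate the hydroxyl of 5 in step 3; that borinate is hydrolysed in the aqueous coupling medium, so 6 is drawn with a free hydroxyl.

**Route**

Step 1
Reactants: 1 3,5-dibromophenol
Product: 2 1,3-dibromo-5-[(4-methoxybenzyl)oxy]benzene
Conditions: 4-methoxybenzyl chloride, K2CO3, Bu4NI (cat.), DMF, 60 °C
Reagents that add atoms: 4-methoxybenzyl chloride, COc1ccc(CCl)cc1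
Why: Williamson etherification of an acidic phenol; the PMB ether should stand up to amide bases, organolithiums and palladium catalysis and can be removed later with acid together with the tert-butyl ester.

Step 2
Reactants: 2 1,3-dibromo-5-[(4-methoxybenzyl)oxy]benzene
Product: 4 1,3-dibromo-2-iodo-5-[(4-methoxybenzyl)oxy]benzene, via aryllithium 3 (not isolated)
Conditions: LiN(i-Pr)2, THF, –78 °C; then I2, –78 °C → rt
Reagents that add atoms: iodine, [I][I]
Why: Deprotonation by the lithium amide should occur at the C–H flanked by both bromines, the most acidic ring position, and the 2,6-dibromoaryllithium is stable at –78 °C and is iodinated on quenching (halogen-directed metalation and iodinolysis).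

Step 3
Reactants: 4 1,3-dibromo-2-iodo-5-[(4-methoxybenzyl)oxy]benzene; 5 2-methylpent-4-en-1-ol (racemic)
Product: 7 5-{2,6-dibromo-4-[(4-methoxybenzyl)oxy]phenyl}-2-methylpentan-1-ol (racemic), via alkylborane 6 (not isolated)
Conditions: 5, 9-BBN, THF, 0 °C → rt; then 4, PdCl2(dppf) (cat.), Cs2CO3, DMF/H2O, 40 °C
Reagents that add atoms: none
Why: Anti-Markovnikov hydroboration gives the primary alkylborane, and in the B-alkyl Suzuki–Miyaura coupling zerovalent palladium should insert into C–I far faster than into the flanking C–Br bonds at 40 °C.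

Step 4
Reactants: 7 5-{2,6-dibromo-4-[(4-methoxybenzyl)oxy]phenyl}-2-methylpentan-1-ol
Product: 8 5-{2,6-dibromo-4-[(4-methoxybenzyl)oxy]phenyl}-2-methylpentanal (racemic)
Conditions: PhI(OAc)2, TEMPO (cat.), CH2Cl2, rt
Reagents that add atoms: none
Why: Oxoammonium-catalysed oxidation of a primary alcohol stops at the aldehyde and leaves the aryl bromides and the PMB ether alone.

Step 5
Reactants: 8 5-{2,6-dibromo-4-[(4-methoxybenzyl)oxy]phenyl}-2-methylpentanal
Product: 9 (S)-5-bromo-7-[(4-methoxybenzyl)oxy]-1-methyl-1,2,3,4-tetrahydronaphthalene-1-carbaldehyde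
Conditions: Pd(OAc)2 (cat.), 4-tert-butyl-2-[2-(diphenylphosphino)phenyl]-4,5-dihydrooxazole (tBu-PHOX, single enantiomer, see remark), Cs2CO3, t-BuOH, 80 °C
Reagents that add atoms: none
Why: Palladium-catalysed asymmetric intramolecular α-arylation of an α-branched aldehyde closes ring A and sets the quaternary C4 as (S) by ligand control of the enolate face in the C–C reductive elimination; the two bromines are equivalent, so either closure gives the same tetralin and the remaining bromine sits on the future C9.

Step 6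
Reactants: 9 (S)-5-bromo-7-[(4-methoxybenzyl)oxy]-1-methyl-1,2,3,4-tetrahydronaphthalene-1-carbaldehyde
Product: 10 (S)-5-bromo-7-[(4-methoxybenzyl)oxy]-1-methyl-1,2,3,4-tetrahydronaphthalene-1-carboxylic acid
Conditions: NaClO2, NaH2PO4, 2-methylbut-2-ene, t-BuOH/H2O, rt
Reagents that add atoms: sodium chlorite, [Na+].[O-]Cl=O
Why: Pinnick oxidation tolerates the hindered neopentyl-type aldehyde, cannot epimerise the quaternary centre, and the alkene scavenger keeps hypochlorite away from the electron-rich arene.

Step 7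
Reactants: 10 (S)-5-bromo-7-[(4-methoxybenzyl)oxy]-1-methyl-1,2,3,4-tetrahydronaphthalene-1-carboxylic acid
Product: 11 tert-butyl (S)-5-bromo-7-[(4-methoxybenzyl)oxy]-1-methyl-1,2,3,4-tetrahydronaphthalene-1-carboxylate
Conditions: tert-butyl 2,2,2-trichloroacetimidate, CH2Cl2/cyclohexane, rt
Reagents that add atoms: tert-butyl 2,2,2-trichloroacetimidate, CC(C)(C)OC(=N)C(Cl)(Cl)Cl
Why: The acid protonates the imidate and its carboxylate captures the tert-butyl cation at oxygen, so hindrance at the carbonyl does not matter, and the resulting ester removes the acidic proton before the lithiation.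

Step 8
Reactants: 12 3,4-dimethoxycyclobut-3-ene-1,2-dione (dimethyl squarate)
Product: 14 3-methoxy-4-(propan-2-yl)cyclobut-3-ene-1,2-dione, via hydroxycyclobutenone adduct 13 (not isolated)
Conditions: i-PrMgCl, THF, –78 °C; then aq. HCl (12 M), CH2Cl2, rt
Reagents that add atoms: isopropylmagnesium chloride, CC(C)[Mg]Cl; water, O
Why: 1,2-Addition of the Grignard reagent to one squarate carbonyl followed by acid-promoted ionisation of the tertiary alcohol, hydration of the alkoxy-stabilised cation and loss of methanol is the standard route from squarates to 3-alkyl-4-alkoxycyclobutenediones.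

Step 9
Reactants: 11 tert-butyl (S)-5-bromo-7-[(4-methoxybenzyl)oxy]-1-methyl-1,2,3,4-tetrahydronaphthalene-1-carboxylate; 14 3-methoxy-4-(propan-2-yl)cyclobut-3-ene-1,2-dione
Product: 16 tert-butyl (1S)-5-[1-hydroxy-2-methoxy-4-oxo-3-(propan-2-yl)cyclobut-2-en-1-yl]-7-[(4-methoxybenzyl)oxy]-1-methyl-1,2,3,4-tetrahydronaphthalene-1-carboxylate (carbinol epimers), via aryllithium 15 (not isolated)
Conditions: n-BuLi, THF, –78 °C; then 14, –78 °C; aq. NH4Cl
Reagents that add atoms: none
Why: Bromine–lithium exchange is faster than attack on the hindered tert-butyl ester, and the aryllithium should add to the more electrophilic carbonyl of 14 (the one on the methoxy-bearing carbon, not the vinylogous-ester carbonyl), which places OMe next to the future C11.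

Step 10
Reactants: 16 tert-butyl (1S)-5-[1-hydroxy-2-methoxy-4-oxo-3-(propan-2-yl)cyclobut-2-en-1-yl]-7-[(4-methoxybenzyl)oxy]-1-methyl-1,2,3,4-tetrahydronaphthalene-1-carboxylate
Product: 19 tert-butyl (1S)-6-methoxy-9-[(4-methoxybenzyl)oxy]-1-methyl-5,8-dioxo-7-(propan-2-yl)-1,2,3,4,5,8-hexahydrophenanthrene-1-carboxylate, via vinylketene 17 (not isolated), via hydroquinone 18 (not isolated)
Conditions: p-xylene, 138 °C, Ar; then Ag2O, Et2O, rt
Reagents that add atoms: none
Why: Moore rearrangement: conrotatory opening of the cyclobutenone with the hydroxyl turning outward gives the vinylketene, which closes by 6π electrocyclisation onto C8 (the only free ortho position) and tautomerises to the hydroquinone that Ag2O oxidises, so C14 (next to iPr) ends on C8 and C11 (next to OMe) on C9.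

Step 11
Reactants: 19 tert-butyl (1S)-6-methoxy-9-[(4-methoxybenzyl)oxy]-1-methyl-5,8-dioxo-7-(propan-2-yl)-1,2,3,4,5,8-hexahydrophenanthrene-1-carboxylate
Product: 20 (1S)-9-hydroxy-6-methoxy-1-methyl-5,8-dioxo-7-(propan-2-yl)-1,2,3,4,5,8-hexahydrophenanthrene-1-carboxylic acid
Conditions: TFA, anisole, CH2Cl2, 0 °C → rt
Reagents that add atoms: none
Why: Acidolysis cleaves the tert-butyl ester and the PMB ether through their stabilised cations in one operation, anisole traps the benzyl cation, and the quinone and its enol-ether methoxy are inert to anhydrous acid.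

Step 12
Reactants: 20 (1S)-9-hydroxy-6-methoxy-1-methyl-5,8-dioxo-7-(propan-2-yl)-1,2,3,4,5,8-hexahydrophenanthrene-1-carboxylic acid
Product: 22 (1S)-9-acetoxy-6-methoxy-1-methyl-5,8-dioxo-7-(propan-2-yl)-1,2,3,4,5,8-hexahydrophenanthrene-1-carboxylic acid, via mixed anhydride 21 (not isolated)
Conditions: Ac2O, pyridine, DMAP (cat.), CH2Cl2, 0 °C → rt; then H2O/THF, rt
Reagents that add atoms: acetic anhydride, CC(=O)OC(C)=O
Why: DMAP-catalysed acetylation esterifies the peri phenol, and the mixed anhydride formed at the carboxyl is cleaved by water at its unhindered acetyl carbonyl, returning the free acid.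

Step 13
Reactants: 22 (1S)-9-acetoxy-6-methoxy-1-methyl-5,8-dioxo-7-(propan-2-yl)-1,2,3,4,5,8-hexahydrophenanthrene-1-carboxylic acid
Product: 24 (1S,4R)-9-acetoxy-5,8-dihydroxy-6-methoxy-1-methyl-7-(propan-2-yl)-1,2,3,4-tetrahydrophenanthrene-1,4-carbolactone, via photoenol 23 (not isolated)
Conditions: hν (405–420 nm LEDs), degassed dry MeCN (0.005 M), 20 °C, Ar; used crude in step 14
Reagents that add atoms: none
Why: Proposed new method: excitation of the quinone n,π* band should let the C11 carbonyl oxygen (the ketone-like carbonyl, not the vinylogous-ester one at C14) take a C1 hydrogen through a six-membered transition state, giving the dienol quinone methide 23 with an electrophilic exocyclic C1, to which the C4 carboxyl adds while ring C ends as the hydroquinone, so the step is redox-neutral. The closest known reaction type is the photoenolisation of 5-alkyl-1,4-naphthoquinones, whose quinone methide photoenols are captured at the benzylic carbon by water and other external nucleophiles; capture by an internal carboxyl to form a bridged lactone has not been shown. The lactone ring closes 6-exo-trig (counted through C2 and C3) onto the exocyclic C1=C10 bond from a ring A boat with the carboxyl pseudoaxial. The new C1 centre (R) is controlled by C4 (S), since the carboxyl can reach C1 only on its own face and the bicyclo[2.2.2] lactone can only be cis-bridged. The step needs site selectivity for C1–H and a productive excited state: C1–H is the only weak, benzylic C–H held at 1,5-distance from a quinone oxygen, the C7 phenol is masked as the acetate because a free peri hydroxyl would drain the excitation by proton transfer, and light above 400 nm is not absorbed by product 24.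

Step 14
Reactants: 24 (1S,4R)-9-acetoxy-5,8-dihydroxy-6-methoxy-1-methyl-7-(propan-2-yl)-1,2,3,4-tetrahydrophenanthrene-1,4-carbolactone
Product: 25 (1S,4R)-9-acetoxy-6-methoxy-1-methyl-5,8-dioxo-7-(propan-2-yl)-1,2,3,4,5,8-hexahydrophenanthrene-1,4-carbolactone
Conditions: Ag2O, MgSO4, CH2Cl2, rt, dark
Reagents that add atoms: none
Why: Ag2O oxidises the hydroquinone to the quinone without touching the lactone or the aryl acetate; an acetyl shift between the peri oxygens on C7 and C14 of 24 would be reversible, so the oxidation should still draw the mixture to 25.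

Step 15
Reactants: 25 (1S,4R)-9-acetoxy-6-methoxy-1-methyl-5,8-dioxo-7-(propan-2-yl)-1,2,3,4,5,8-hexahydrophenanthrene-1,4-carbolactone
Product: 26 (1S,4R)-9-hydroxy-6-methoxy-1-methyl-5,8-dioxo-7-(propan-2-yl)-1,2,3,4,5,8-hexahydrophenanthrene-1,4-carbolactone (CNP0271770.1; C1 R and C4 S in the overview labels)
Conditions: NH4OAc, MeOH/H2O (4:1), rt
Reagents that add atoms: none
Why: Near-neutral methanolysis selectively removes the activated aryl acetate (a good phenoxide leaving group peri to a carbonyl), while the bridged lactone and the C12 methoxy, which stronger amine nucleophiles could displace, should be left intact.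

**Compound list**

1 | 3,5-dibromophenol | Oc1cc(Br)cc(Br)c1 | starting material
2 | 1,3-dibromo-5-[(4-methoxybenzyl)oxy]benzene | COc1ccc(COc2cc(Br)cc(Br)c2)cc1 | intermediate
3 | 2,6-dibromo-4-[(4-methoxybenzyl)oxy]phenyllithium (formed in situ) | [Li]c1c(Br)cc(OCc2ccc(OC)cc2)cc1Br | intermediate
4 | 1,3-dibromo-2-iodo-5-[(4-methoxybenzyl)oxy]benzene | COc1ccc(COc2cc(Br)c(I)c(Br)c2)cc1 | intermediate
5 | 2-methylpent-4-en-1-ol (racemic) | C=CCC(C)CO | starting material
6 | 5-(9-borabicyclo[3.3.1]nonan-9-yl)-2-methylpentan-1-ol (formed in situ) | CC(CO)CCCB1C2CCCC1CCC2 | intermediate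
7 | 5-{2,6-dibromo-4-[(4-methoxybenzyl)oxy]phenyl}-2-methylpentan-1-ol (racemic) | COc1ccc(COc2cc(Br)c(CCCC(C)CO)c(Br)c2)cc1 | intermediate
8 | 5-{2,6-dibromo-4-[(4-methoxybenzyl)oxy]phenyl}-2-methylpentanal (racemic) | COc1ccc(COc2cc(Br)c(CCCC(C)C=O)c(Br)c2)cc1 | intermediate
9 | (S)-5-bromo-7-[(4-methoxybenzyl)oxy]-1-methyl-1,2,3,4-tetrahydronaphthalene-1-carbaldehyde | O=C[C@@]1(C)CCCc2c(Br)cc(OCc3ccc(OC)cc3)cc21 | intermediate
10 | (S)-5-bromo-7-[(4-methoxybenzyl)oxy]-1-methyl-1,2,3,4-tetrahydronaphthalene-1-carboxylic acid | OC(=O)[C@@]1(C)CCCc2c(Br)cc(OCc3ccc(OC)cc3)cc21 | intermediate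
11 | tert-butyl (S)-5-bromo-7-[(4-methoxybenzyl)oxy]-1-methyl-1,2,3,4-tetrahydronaphthalene-1-carboxylate | CC(C)(C)OC(=O)[C@@]1(C)CCCc2c(Br)cc(OCc3ccc(OC)cc3)cc21 | intermediate
12 | 3,4-dimethoxycyclobut-3-ene-1,2-dione (dimethyl squarate) | COC1=C(OC)C(=O)C1=O | starting material
13 | 4-hydroxy-2,3-dimethoxy-4-(propan-2-yl)cyclobut-2-en-1-one (racemic, formed in situ as its magnesium alkoxide) | COC1=C(OC)C(O)(C(C)C)C1=O | intermediate
14 | 3-methoxy-4-(propan-2-yl)cyclobut-3-ene-1,2-dione | COC1=C(C(C)C)C(=O)C1=O | intermediate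
15 | tert-butyl (S)-5-lithio-7-[(4-methoxybenzyl)oxy]-1-methyl-1,2,3,4-tetrahydronaphthalene-1-carboxylate (formed in situ) | CC(C)(C)OC(=O)[C@@]1(C)CCCc2c([Li])cc(OCc3ccc(OC)cc3)cc21 | intermediate
16 | tert-butyl (1S)-5-[1-hydroxy-2-methoxy-4-oxo-3-(propan-2-yl)cyclobut-2-en-1-yl]-7-[(4-methoxybenzyl)oxy]-1-methyl-1,2,3,4-tetrahydronaphthalene-1-carboxylate (carbinol epimers) | COC1=C(C(C)C)C(=O)C1(O)c1cc(OCc3ccc(OC)cc3)cc2c1CCC[C@]2(C)C(=O)OC(C)(C)C | intermediate
17 | tert-butyl (1S)-5-[(1Z)-1-hydroxy-2-methoxy-4-oxo-3-(propan-2-yl)buta-1,3-dien-1-yl]-7-[(4-methoxybenzyl)oxy]-1-methyl-1,2,3,4-tetrahydronaphthalene-1-carboxylate (vinylketene, formed in situ) | CC(C)C(=C=O)/C(OC)=C(/O)c1cc(OCc3ccc(OC)cc3)cc2c1CCC[C@]2(C)C(=O)OC(C)(C)C | intermediate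
18 | tert-butyl (1S)-5,8-dihydroxy-6-methoxy-9-[(4-methoxybenzyl)oxy]-1-methyl-7-(propan-2-yl)-1,2,3,4-tetrahydrophenanthrene-1-carboxylate (hydroquinone, formed in situ) | COc1c(C(C)C)c(O)c2c(OCc4ccc(OC)cc4)cc3c(c2c1O)CCC[C@]3(C)C(=O)OC(C)(C)C | intermediate
19 | tert-butyl (1S)-6-methoxy-9-[(4-methoxybenzyl)oxy]-1-methyl-5,8-dioxo-7-(propan-2-yl)-1,2,3,4,5,8-hexahydrophenanthrene-1-carboxylate | COC1=C(C(C)C)C(=O)c2c(OCc4ccc(OC)cc4)cc3c(c2C1=O)CCC[C@]3(C)C(=O)OC(C)(C)C | intermediate
20 | (1S)-9-hydroxy-6-methoxy-1-methyl-5,8-dioxo-7-(propan-2-yl)-1,2,3,4,5,8-hexahydrophenanthrene-1-carboxylic acid | COC1=C(C(C)C)C(=O)c2c(O)cc3c(c2C1=O)CCC[C@]3(C)C(=O)O | intermediate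
21 | acetic (1S)-9-acetoxy-6-methoxy-1-methyl-5,8-dioxo-7-(propan-2-yl)-1,2,3,4,5,8-hexahydrophenanthrene-1-carboxylic anhydride (formed in situ) | COC1=C(C(C)C)C(=O)c2c(OC(C)=O)cc3c(c2C1=O)CCC[C@]3(C)C(=O)OC(C)=O | intermediate
22 | (1S)-9-acetoxy-6-methoxy-1-methyl-5,8-dioxo-7-(propan-2-yl)-1,2,3,4,5,8-hexahydrophenanthrene-1-carboxylic acid (key-step precursor) | COC1=C(C(C)C)C(=O)c2c(OC(C)=O)cc3c(c2C1=O)CCC[C@]3(C)C(=O)O | intermediate
23 | (1S)-9-acetoxy-5-hydroxy-6-methoxy-1-methyl-8-oxo-7-(propan-2-yl)-1,2,3,8-tetrahydrophenanthrene-1-carboxylic acid (dienol quinone methide with exocyclic C4=C4a bond, formed in situ) | COC1=C(C(C)C)C(=O)C2=C(OC(C)=O)C=C3C(C2=C1O)=CCC[C@]3(C)C(=O)O | intermediate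
24 | (1S,4R)-9-acetoxy-5,8-dihydroxy-6-methoxy-1-methyl-7-(propan-2-yl)-1,2,3,4-tetrahydrophenanthrene-1,4-carbolactone (carboxyl carbon on C1, ring oxygen on C4) | COc1c(C(C)C)c(O)c2c(OC(C)=O)cc3c(c2c1O)[C@H]1CC[C@]3(C)C(=O)O1 | intermediate
25 | (1S,4R)-9-acetoxy-6-methoxy-1-methyl-5,8-dioxo-7-(propan-2-yl)-1,2,3,4,5,8-hexahydrophenanthrene-1,4-carbolactone | COC1=C(C(C)C)C(=O)c2c(OC(C)=O)cc3c(c2C1=O)[C@H]1CC[C@]3(C)C(=O)O1 | intermediate
26 | (1S,4R)-9-hydroxy-6-methoxy-1-methyl-5,8-dioxo-7-(propan-2-yl)-1,2,3,4,5,8-hexahydrophenanthrene-1,4-carbolactone (CNP0271770.1) | COC1=C(C(C)C)C(=O)c2c(O)cc3c(c2C1=O)[C@H]1CC[C@]3(C)C(=O)O1 | target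

**Step count**

Total: 15 steps. Longest linear sequence: 14 steps (steps 1–7 and 9–15 from 1); step 8 is a one-step branch from 12.

**Steps most likely to fail**

1. Step 13 (photochemical lactonisation, proposed new method). The photoenol may return to the quinone by reverse hydrogen transfer faster than the carboxyl adds. The methoxy-substituted quinone may also have a low-lying π,π* state that abstracts hydrogen poorly. Fallback by known chemistry, setting out from 22: Wohl–Ziegler bromination (NBS, AIBN cat., PhCF3, 80 °C) should give (1S)-9-acetoxy-4-bromo-6-methoxy-1-methyl-5,8-dioxo-7-(propan-2-yl)-1,2,3,4,5,8-hexahydrophenanthrene-1-carboxylic acid F1 as a mixture of bromide epimers. Bromination should prefer the ring A benzylic position because its pseudoaxial C–H is aligned with the π system, whereas the isopropyl methine C–H is held in the ring plane by its two flanking substituents; the fully substituted quinone double bond should be a poor radical trap. Treating F1 with Ag2O in MeCN ionises the bromide, and the carboxylate closes the lactone. Both epimers converge because only the cis-bridged lactone can form. This comes back to the route at 25 without a reoxidation.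

2. Step 5 (asymmetric α-arylation). Facial discrimination in the C–C reductive elimination may be poor, or the second C–Br bond may be reduced during the reaction. Fallback, setting out from 8: cyclisation with an achiral ligand (Pd(OAc)2, Xantphos, Cs2CO3, dioxane, 80 °C) should give racemic 5-bromo-7-[(4-methoxybenzyl)oxy]-1-methyl-1,2,3,4-tetrahydronaphthalene-1-carbaldehyde F2. Pinnick oxidation as in step 6 gives the racemic acid F3, and esterification as in step 7 gives the racemic tert-butyl ester F4. Preparative chromatography of F4 on a chiral stationary phase then delivers the (S)-enantiomer. This comes back to the route at 11.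

3. Step 3 (B-alkyl Suzuki coupling). Transmetalation at the doubly ortho-substituted arylpalladium iodide may be slow, so that the alkylborane decomposes or the C–Br bonds begin to couple. Fallback, setting out from 4 and 5: a Heck reaction under ligand-free phase-transfer conditions (Pd(OAc)2, Bu4NCl, NaHCO3, DMF, 60 °C) should give (E)-5-{2,6-dibromo-4-[(4-methoxybenzyl)oxy]phenyl}-2-methylpent-4-en-1-ol F5 together with double-bond isomers. Diimide reduction (2-nitrobenzenesulfonyl hydrazide, Et3N, CH2Cl2, rt) saturates all alkene isomers without touching C–Br or the PMB ether. This comes back to the route at 7; any aldehyde 8 formed by palladium migration along the chain is the next intermediate anyway.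

**Further compounds**

F1 | step 13 | (1S)-9-acetoxy-4-bromo-6-methoxy-1-methyl-5,8-dioxo-7-(propan-2-yl)-1,2,3,4,5,8-hexahydrophenanthrene-1-carboxylic acid (bromide epimers) | COC1=C(C(C)C)C(=O)c2c(OC(C)=O)cc3c(c2C1=O)C(Br)CC[C@]3(C)C(=O)O
F2 | step 5 | racemic 5-bromo-7-[(4-methoxybenzyl)oxy]-1-methyl-1,2,3,4-tetrahydronaphthalene-1-carbaldehyde | O=CC1(C)CCCc2c(Br)cc(OCc3ccc(OC)cc3)cc21
F3 | step 5 | racemic 5-bromo-7-[(4-methoxybenzyl)oxy]-1-methyl-1,2,3,4-tetrahydronaphthalene-1-carboxylic acid | OC(=O)C1(C)CCCc2c(Br)cc(OCc3ccc(OC)cc3)cc21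
F4 | step 5 | racemic tert-butyl 5-bromo-7-[(4-methoxybenzyl)oxy]-1-methyl-1,2,3,4-tetrahydronaphthalene-1-carboxylate | CC(C)(C)OC(=O)C1(C)CCCc2c(Br)cc(OCc3ccc(OC)cc3)cc21
F5 | step 3 | (E)-5-{2,6-dibromo-4-[(4-methoxybenzyl)oxy]phenyl}-2-methylpent-4-en-1-ol | COc1ccc(COc2cc(Br)c(/C=C/CC(C)CO)c(Br)c2)cc1
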